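## Analysis of the target

The target 17 is a 2,3,4-trisubstituted tetrahydrofuran lignan. The ring is numbered O1, C2 (4-hydroxy-3-methoxyphenyl, the guaiacyl ring), C3 (CH2OH), C4 (side chain) and C5 (CH2); the side chain is an exocyclic carbinol carbon that carries OH and a 3,4-dihydroxyphenyl ring. There are four stereocentres, C2 (S), C3 (R), C4 (S) and the carbinol carbon (R). The three ring substituents are all-trans (2,3-trans and 3,4-trans), and the carbinol centre is defined only relative to C4, outside the ring. The sensitive groups are three phenols (two of them an oxidisable catechol) and two benzylic C–O bonds (C2–O1 and the carbinol C–OH), each para to a ring oxygen and therefore acid-labile and prone to hydrogenolysis. The difficulty lies in three contiguous stereocentres on a flexible five-membered ring plus a fourth outside it, in the absolute configuration, and in the two different aryl groups, which rule out simple dimerisation logic. The strategy rests on one feature: O1–C2 is the C=O of an aryl aldehyde, and C3–C4–C5 is a three-carbon unit whose central carbon C4 carries exactly one further carbon, the carbinol carbon. That is the pattern of a trimethylenemethane unit with a carboxyl-level carbon on C3, so the ring maps onto a [3+2] union with an aldehyde, and the exocyclic methylene on C4 becomes the handle for the carbinol carbon.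

## Retrosynthetic reasoning

17 ⇒ 16. The three phenolic O–H bonds are traced back to benzyl ethers. Benzyl survives every reagent class used earlier (organometallics, hydrides, peracid, Lewis acid, zerovalent palladium), so one hydrogenolysis at the end unmasks all three phenols.

16 ⇒ 15. The C3 CH2OH is taken back to a methyl ester. The ester is what the ring-forming step needs to stabilise the nucleophilic carbon, and it keeps C3 epimerisable so that the 2,3-trans relationship can settle thermodynamically. Reducing it late also avoids protecting a primary alcohol.

15 ⇒ 14. The carbinol C–H bond is cut, leading to the aryl ketone 14. Hydride addition to this ketone should be steered by the ring (chelation through O1, or the Felkin–Anh model with C3 as the large group) to the (R)-carbinol. Direct aryl addition to an aldehyde is expected to give the opposite epimer, so the centre is set by reduction.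

14 ⇒ 13 ⇒ 10 + 12. The bond between the carbinol carbon and the catechol ring is cut. This brings in the second, different aryl group late, as the Grignard reagent 12 made from the bromide 11, and leaves the aldehyde 10 as the ring-bearing partner. The alcohol mixture 13 is only a relay to the ketone, so its configuration is irrelevant.

10 ⇒ 9 ⇒ 8. The C4 formyl group is traced to an exocyclic methylene via the spiro-epoxide 9 and a 1,2-hydride shift. No carbon is added; only the oxidation level changes. C4 ends up α to an aldehyde, so the 3,4-trans relationship is reached by equilibration.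

8 ⇒ 6 + 7. The ring is cut at C2–C3 and O1–C5. This is the only disconnection that turns the ring into two simple partners, O-benzylvanillin 7 and the silyl acetate 6, while creating C2 under catalyst control. The forward reaction has to form both bonds, place the ester next to the aryl-bearing carbon, leave the methylene exocyclic, and give the 2,3-trans (2S,3S) ester.

6 ⇒ 5 ⇒ 3 + 4, and 3 ⇒ 2 ⇒ 1. In 6 the ester is cis to the acetoxymethyl group, and a free alcohol in that position would close to a butenolide. The acetate is therefore derived directly from the silyl ether 5. The trisubstituted alkene of 5 is cut between C3 and the CH2SiMe3 group, which leads to a syn carbocupration of the alkynoate 3 with the Grignard reagent 4 and fixes the E geometry. 3 comes from the propargyl silyl ether 1 by C-acylation of its acetylide 2.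

## Alternatives that were turned down

Alternative 1: Prins–pinacol ring construction.
- Disconnection: C2–C3 and C4–C5. The ring is traced to the cyclic acetal A2, in which 7 is condensed with a tertiary allylic 1,2-diol that carries the catechol ring on its quaternary carbinol carbon.
- Forward key step: SnCl4 opens the acetal carbon of A2 to an aryl oxocarbenium ion, and the alkene terminus closes a six-membered ring onto it (C2–C3). The resulting cation is quenched by a ring-contracting pinacol shift: the O1-bearing CH2 moves to C4 (C4–C5) and the carbinol carbon becomes the aryl ketone of A1.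
- For: one operation makes two C–C bonds and all three ring stereocentres by chirality transfer from one quaternary centre. A chair with both aryl groups equatorial and an E alkene leads to the all-trans ring. The aroyl group arrives complete, so steps 5 to 8 of the chosen route would not be needed. On bonds formed per step and on the length of the endgame this alternative is stronger.
- Against: the stereochemical information must be stored in a tertiary, benzylic, para-oxygenated carbinol centre. That centre is laborious to make as one enantiomer and is exactly the kind that SnCl4 ionises. The alkene is 1,2-disubstituted with an allylic silyloxy group, so the Prins cation is secondary and inductively destabilised; this slows cyclisation and invites oxonia-Cope scrambling. In the pinacol step the electron-rich aryl group is a better migrating group than the ring CH2 and can divert the cation. The silyl ether and the benzylic C2–O1 bond must also survive SnCl4.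
- Comparison: what A1 saves after ring closure is spent on making A2, and the risk sits in a precursor that is costly to remake. The chosen route offers ring formation without strong acid, absolute configuration from a catalyst, and partners that are bought or made in three steps.

Alternative 2: rhodium carbene C–H insertion.
- Disconnection: C2–C3 only. The precursor is the acyclic α-diazo ester A4, in which C4 and the carbinol centre are already set and the guaiacyl unit is attached as a benzyl-type ether on the C5 oxygen.
- Forward key step: Rh2(PTTL)4, dirhodium tetrakis[N-phthaloyl-tert-leucinate] of the handedness required for A3, decomposes the diazo group of A4. The carbene on C3 inserts in a 1,5-fashion into the benzylic C2–H bond and gives the tetrahydrofuran A3.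
- For: the C–H bond is doubly activated (α to oxygen, benzylic to an electron-rich ring), and five-membered ring formation is the normal preference. The side chain with both stereocentres is complete before the ring is made, so the carbinol centre does not depend on a late substrate-controlled reduction; on that point it is stronger than the chosen route. After A3 only ester reduction and deprotection remain.
- Against: the carbene carbon carries an alkyl group with a tertiary β-hydrogen (C4–H), so 1,2-hydride shift to an alkene competes with insertion. The catalyst must set C2 and C3 in a substrate that already has two stereocentres, matched or mismatched. Insertions of this kind tend to give the 2,3-cis ring, which would need epimerisation at C3. A4 requires a long linear sequence (stereoselective side-chain construction, etherification, diazo transfer to a mono-ester) with four protecting groups, and the uncertain step comes at its very end.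
- Comparison: the chosen route is convergent and runs its uncertain step on a purchased aldehyde and a three-step donor, so a failure there costs little. It pays for this with a longer sequence after the ring is made and with a carbinol centre that relies on substrate control.

Alternative 3: oxidative cyclobutane opening.
- Disconnection: O1–C2 and the carbinol C–O bond are cut, and the bond between C2 and the carbinol carbon is re-formed. This leads to the cyclobutane A6 (head-to-head, aryl groups cis, the two CH2O groups cis on the other face, one free and one acetylated).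
- Forward key step: FeCl3·6H2O in wet acetone oxidises the free guaiacyl phenol of A6, and the strained benzylic–benzylic ring bond breaks. The quinone methide at C2 is trapped by the free CH2OH (O1–C2), and the benzylic cation on the other side is trapped by water, giving A5.
- For: a single [2+2] dimerisation builds the skeleton with the C3/C4 relationship. The key step forms the ring and both C–O bonds without protecting the reacting phenol. From A5 only deacetylation and debenzylation remain. In step economy this is the shortest of the four strategies.
- Against: the two aryl groups and the two CH2O groups of A6 are different. The cyclobutane therefore needs a crossed head-to-head photodimerisation (statistical mixtures) or desymmetrisation of a symmetric dimer at two places. A dimer with cis aryl and cis CH2 groups is meso when symmetric, so the absolute configuration has no built-in source. C2 and the carbinol centre both arise by trapping planar cationic intermediates, the carbinol by external water with no strong control element. The catechol unit also sits in an oxidising medium.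
- Comparison: shorter on paper, but the unsymmetrical substitution and the single enantiomer are exactly what it does not solve. The chosen route takes the absolute configuration from a catalyst, the two aryl groups from two separate reagents, and the carbinol configuration from an oxidation–reduction pair.

Key step: step 4

Assumption: the sense of induction of the phosphoramidite is not assigned here; of the two accessible ligand antipodes, the one that delivers (2S)-8 is used.

## Route

Step 1
Reactants: 1 tert-butyldimethyl(prop-2-yn-1-yloxy)silane
Product: 3 methyl 4-[(tert-butyldimethylsilyl)oxy]but-2-ynoate, via lithium acetylide of the propargyl ether 2 (not isolated)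
Conditions: n-BuLi, THF, −78 °C; then ClCO2Me, −78 to 0 °C
Reagents that add atoms: methyl chloroformate, COC(=O)Cl
Why: Deprotonation of the terminal alkyne and C-acylation of the lithium acetylide is a standard alkynoate synthesis, and the silyl ether is inert to n-BuLi at −78 °C.

Step 2
Reactants: 3 methyl 4-[(tert-butyldimethylsilyl)oxy]but-2-ynoate; 4 (trimethylsilyl)methylmagnesium chloride
Product: 5 methyl (E)-4-[(tert-butyldimethylsilyl)oxy]-3-[(trimethylsilyl)methyl]but-2-enoate
Conditions: CuI (10 mol%), THF, −78 °C; sat. aq NH4Cl added at −78 °C
Reagents that add atoms: none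
Why: Copper-catalysed conjugate addition (carbocupration) of the Grignard reagent to the alkynoate is a syn addition, and protonation at −78 °C, before the adduct can equilibrate through the allenolate, places H cis to the new CH2SiMe3 group, so the ester is trans to CH2SiMe3 (E). The silyl ether is not a leaving group, so neither SN2' displacement nor reduction competes.

Step 3
Reactants: 5 methyl (E)-4-[(tert-butyldimethylsilyl)oxy]-3-[(trimethylsilyl)methyl]but-2-enoate
Product: 6 methyl (E)-3-(acetoxymethyl)-4-(trimethylsilyl)but-2-enoate
Conditions: Ac2O, Cu(OTf)2 (5 mol%), CH2Cl2, 0 °C to rt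
Reagents that add atoms: acetic anhydride, CC(=O)OC(C)=O
Why: Lewis-acid-catalysed acetolysis exchanges the silyl ether directly for the acetate (the ether oxygen is acylated and silicon leaves as its acetate), so the free hydroxy ester, which is cis to the ester and would close to the butenolide, is never formed. The allylsilane is conjugated to the ester and is therefore a poor nucleophile, which should keep it out of protodesilylation or acylation; the alkene geometry is untouched.

Step 4
Reactants: 6 methyl (E)-3-(acetoxymethyl)-4-(trimethylsilyl)but-2-enoate; 7 4-(benzyloxy)-3-methoxybenzaldehyde (O-benzylvanillin)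
Product: 8 methyl (2S,3S)-2-[4-(benzyloxy)-3-methoxyphenyl]-4-methylidenetetrahydrofuran-3-carboxylate (2,3-trans)
Conditions: Pd(dba)2 (5 mol%), chiral phosphoramidite L* (10 mol%; 1,1'-bi-2-naphthol phosphite core with a trans-2,5-bis(2-naphthyl)pyrrolidine on phosphorus), In(acac)3 (10 mol%), 6 (1.6 equiv), toluene, 25 to 45 °C
Reagents that add atoms: none
Why: Zerovalent palladium ionises the allylic acetate of 6 and the released acetate removes the trimethylsilyl group, giving a zwitterionic trimethylenemethane–palladium complex whose negative charge is held on the ester-bearing carbon. That carbon attacks the carbonyl of 7, which In(acac)3 activates, and forms C2–C3; the alkoxide then attacks a CH2 terminus of the cationic π-allyl unit and forms O1–C5, a 5-exo-tet-type O-allylation that closes the tetrahydrofuran and leaves the methylene exocyclic on C4. The closest known reaction type is the palladium–phosphoramidite trimethylenemethane [3+2] cycloaddition of the unsubstituted silyl acetate donor with aryl aldehydes; acceptor-substituted donors are known in the same cycloaddition with other π-acceptors, and the present case joins the two. C2 is controlled by the chiral phosphoramidite on palladium, which selects the aldehyde face in the C–C bond formation or, should that addition be reversible, selects between the diastereomeric alkoxides in the ring closure. C3 is controlled by C2: it is α to the ester and allylic, so it can equilibrate under the weakly basic conditions and settles trans to the aryl group. Regioselectivity is secured by the ester, which fixes the nucleophilic carbon so that the ester ends up next to the aryl-bearing carbon, and by the equivalence of the two CH2 termini, which makes the O-closure unambiguous. Chemoselectivity is needed against protodesilylation of the donor and against migration of the exocyclic double bond into conjugation with the ester; the aldehyde is the only electrophile, and an excess of 6, the Lewis-acid cocatalyst and a non-polar solvent at moderate temperature serve this.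

Step 5
Reactants: 8 methyl (2S,3S)-2-[4-(benzyloxy)-3-methoxyphenyl]-4-methylidenetetrahydrofuran-3-carboxylate
Product: 9 methyl (6S,7R)-6-[4-(benzyloxy)-3-methoxyphenyl]-1,5-dioxaspiro[2.4]heptane-7-carboxylate (spiro-epoxide at C4, either configuration at the spiro carbon)
Conditions: mCPBA, NaHCO3, CH2Cl2, 0 °C to rt
Reagents that add atoms: 3-chloroperoxybenzoic acid (mCPBA), O=C(OO)c1cccc(Cl)c1
Why: Prilezhaev epoxidation of the 1,1-disubstituted exocyclic alkene, buffered to protect the acid-sensitive benzylic ether. The configuration of the new spiro centre does not matter because C4 is re-set in the next step.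

Step 6
Reactants: 9 methyl (6S,7R)-6-[4-(benzyloxy)-3-methoxyphenyl]-1,5-dioxaspiro[2.4]heptane-7-carboxylate
Product: 10 methyl (2S,3S,4S)-2-[4-(benzyloxy)-3-methoxyphenyl]-4-formyltetrahydrofuran-3-carboxylate (all-trans)
Conditions: BF3·OEt2 (0.3 equiv), CH2Cl2, −78 to −40 °C, Et3N quench; then DBU (0.1 equiv), CH2Cl2, 0 °C
Reagents that add atoms: none
Why: Meinwald rearrangement: the Lewis acid opens the epoxide at the tertiary carbon C4 and a hydride shifts from the CH2O carbon, pushed by the oxygen, to give the aldehyde. C4 is α to the aldehyde, so catalytic DBU equilibrates it to the 3,4-trans isomer, the more stable arrangement on the ring, while C3 (α only to the ester) is not deprotonated under these conditions.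

Step 7
Reactants: 10 methyl (2S,3S,4S)-2-[4-(benzyloxy)-3-methoxyphenyl]-4-formyltetrahydrofuran-3-carboxylate; 11 4-bromo-1,2-bis(benzyloxy)benzene
Product: 13 methyl (2S,3S,4S)-2-[4-(benzyloxy)-3-methoxyphenyl]-4-{[3,4-bis(benzyloxy)phenyl](hydroxy)methyl}tetrahydrofuran-3-carboxylate as a mixture of carbinol epimers, via 3,4-bis(benzyloxy)phenylmagnesium bromide 12 (not isolated)
Conditions: 11, Mg turnings, THF, 40 °C; then 10, THF, −78 °C; sat. aq NH4Cl
Reagents that add atoms: none
Why: Grignard addition; at −78 °C the aryl Grignard reagent adds to the aldehyde and leaves the methyl ester alone. The carbinol centre is not controlled in the required sense here (the Felkin–Anh and chelate models both predict mainly the S epimer), which is accepted because both epimers converge in step 8; lactonisation onto the C3 ester would need a trans-fused bicycle and should not occur.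

Step 8
Reactants: 13 methyl (2S,3S,4S)-2-[4-(benzyloxy)-3-methoxyphenyl]-4-{[3,4-bis(benzyloxy)phenyl](hydroxy)methyl}tetrahydrofuran-3-carboxylate (epimer mixture)
Product: 14 methyl (2S,3S,4S)-2-[4-(benzyloxy)-3-methoxyphenyl]-4-[3,4-bis(benzyloxy)benzoyl]tetrahydrofuran-3-carboxylate
Conditions: Dess–Martin periodinane, NaHCO3, CH2Cl2, 0 °C to rt
Reagents that add atoms: none
Why: Dess–Martin oxidation of a secondary benzylic alcohol under buffered, non-basic conditions, which spares the epimerisable C3 and C4 centres; both carbinol epimers give the same ketone.

Step 9
Reactants: 14 methyl (2S,3S,4S)-2-[4-(benzyloxy)-3-methoxyphenyl]-4-[3,4-bis(benzyloxy)benzoyl]tetrahydrofuran-3-carboxylate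
Product: 15 methyl (2S,3S,4S)-2-[4-(benzyloxy)-3-methoxyphenyl]-4-{(R)-[3,4-bis(benzyloxy)phenyl](hydroxy)methyl}tetrahydrofuran-3-carboxylate
Conditions: Zn(BH4)2, Et2O, −20 to 0 °C; water, then aqueous potassium sodium tartrate (KNaC4H4O6)
Reagents that add atoms: none
Why: Chelation-controlled ketone reduction: the zinc ion bridges the ketone oxygen and the ring oxygen O1 (six-membered chelate through C5) and hydride is delivered to the face away from the substituted ring carbon C3. The Felkin–Anh model with C3 as the large group predicts the same face, and either model worked through on the (4S) ketone gives the (R)-carbinol; Zn(BH4)2 does not reduce the methyl ester at this temperature.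

Step 10
Reactants: 15 methyl (2S,3S,4S)-2-[4-(benzyloxy)-3-methoxyphenyl]-4-{(R)-[3,4-bis(benzyloxy)phenyl](hydroxy)methyl}tetrahydrofuran-3-carboxylate
Product: 16 {(2S,3R,4S)-2-[4-(benzyloxy)-3-methoxyphenyl]-4-{(R)-[3,4-bis(benzyloxy)phenyl](hydroxy)methyl}tetrahydrofuran-3-yl}methanol
Conditions: LiAlH4, THF, 0 °C; aqueous potassium sodium tartrate (KNaC4H4O6) work-up
Reagents that add atoms: none
Why: LiAlH4 reduces the methyl ester to the primary alcohol; the benzyl ethers, the ring and the four stereocentres are not affected (the C3 descriptor changes from S to R only because the substituent priorities change).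

Step 11
Reactants: 16 {(2S,3R,4S)-2-[4-(benzyloxy)-3-methoxyphenyl]-4-{(R)-[3,4-bis(benzyloxy)phenyl](hydroxy)methyl}tetrahydrofuran-3-yl}methanol
Product: 17 4-{(R)-hydroxy[(3S,4R,5S)-5-(4-hydroxy-3-methoxyphenyl)-4-(hydroxymethyl)tetrahydrofuran-3-yl]methyl}benzene-1,2-diol (CNP0197133.1)
Conditions: H2 (1 atm), 10% Pd on carbon (Pd/C), EtOAc–THF, rt, stopped after uptake of three equivalents of H2
Reagents that add atoms: none
Why: Hydrogenolysis of the three aryl benzyl ethers; in a neutral aprotic solvent the aryl O–benzyl bonds should be cleaved faster than the benzylic C–O bonds of the ring and of the carbinol, and no stereocentre is involved.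

## Compound list

1 | tert-butyldimethyl(prop-2-yn-1-yloxy)silane | C#CCO[Si](C)(C)C(C)(C)C | starting material
2 | lithium acetylide of 1 | [Li]C#CCO[Si](C)(C)C(C)(C)C | intermediate
3 | methyl 4-[(tert-butyldimethylsilyl)oxy]but-2-ynoate | COC(=O)C#CCO[Si](C)(C)C(C)(C)C | intermediate
4 | (trimethylsilyl)methylmagnesium chloride | C[Si](C)(C)C[Mg]Cl | starting material
5 | methyl (E)-4-[(tert-butyldimethylsilyl)oxy]-3-[(trimethylsilyl)methyl]but-2-enoate | COC(=O)/C=C(/C[Si](C)(C)C)CO[Si](C)(C)C(C)(C)C | intermediate
6 | methyl (E)-3-(acetoxymethyl)-4-(trimethylsilyl)but-2-enoate | COC(=O)/C=C(/C[Si](C)(C)C)COC(C)=O | intermediate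
7 | 4-(benzyloxy)-3-methoxybenzaldehyde (O-benzylvanillin) | O=Cc1ccc(OCc2ccccc2)c(OC)c1 | starting material
8 | methyl (2S,3S)-2-[4-(benzyloxy)-3-methoxyphenyl]-4-methylidenetetrahydrofuran-3-carboxylate | COc1cc([C@H]2OCC(=C)[C@@H]2C(=O)OC)ccc1OCc1ccccc1 | intermediate
9 | methyl (6S,7R)-6-[4-(benzyloxy)-3-methoxyphenyl]-1,5-dioxaspiro[2.4]heptane-7-carboxylate, either configuration at the spiro carbon | COc1cc([C@H]2OCC3(CO3)[C@@H]2C(=O)OC)ccc1OCc1ccccc1 | intermediate
10 | methyl (2S,3S,4S)-2-[4-(benzyloxy)-3-methoxyphenyl]-4-formyltetrahydrofuran-3-carboxylate | COc1cc([C@H]2OC[C@@H](C=O)[C@@H]2C(=O)OC)ccc1OCc1ccccc1 | intermediate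
11 | 4-bromo-1,2-bis(benzyloxy)benzene | Brc1ccc(OCc2ccccc2)c(OCc2ccccc2)c1 | starting material
12 | 3,4-bis(benzyloxy)phenylmagnesium bromide | Br[Mg]c1ccc(OCc2ccccc2)c(OCc2ccccc2)c1 | intermediate
13 | methyl (2S,3S,4S)-2-[4-(benzyloxy)-3-methoxyphenyl]-4-{[3,4-bis(benzyloxy)phenyl](hydroxy)methyl}tetrahydrofuran-3-carboxylate, mixture of carbinol epimers | COc1cc([C@H]2OC[C@@H](C(O)c3ccc(OCc4ccccc4)c(OCc5ccccc5)c3)[C@@H]2C(=O)OC)ccc1OCc1ccccc1 | intermediate
14 | methyl (2S,3S,4S)-2-[4-(benzyloxy)-3-methoxyphenyl]-4-[3,4-bis(benzyloxy)benzoyl]tetrahydrofuran-3-carboxylate | COc1cc([C@H]2OC[C@@H](C(=O)c3ccc(OCc4ccccc4)c(OCc5ccccc5)c3)[C@@H]2C(=O)OC)ccc1OCc1ccccc1 | intermediate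
15 | methyl (2S,3S,4S)-2-[4-(benzyloxy)-3-methoxyphenyl]-4-{(R)-[3,4-bis(benzyloxy)phenyl](hydroxy)methyl}tetrahydrofuran-3-carboxylate | COc1cc([C@H]2OC[C@@H]([C@@H](O)c3ccc(OCc4ccccc4)c(OCc5ccccc5)c3)[C@@H]2C(=O)OC)ccc1OCc1ccccc1 | intermediate
16 | {(2S,3R,4S)-2-[4-(benzyloxy)-3-methoxyphenyl]-4-{(R)-[3,4-bis(benzyloxy)phenyl](hydroxy)methyl}tetrahydrofuran-3-yl}methanol | COc1cc([C@H]2OC[C@@H]([C@@H](O)c3ccc(OCc4ccccc4)c(OCc5ccccc5)c3)[C@@H]2CO)ccc1OCc1ccccc1 | intermediate
17 | 4-{(R)-hydroxy[(3S,4R,5S)-5-(4-hydroxy-3-methoxyphenyl)-4-(hydroxymethyl)tetrahydrofuran-3-yl]methyl}benzene-1,2-diol | COc1cc([C@H]2OC[C@@H]([C@@H](O)c3ccc(O)c(O)c3)[C@@H]2CO)ccc1O | target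

## Step count and least certain steps

Total step count: 11. Longest linear sequence: 11 steps, from 1 to 17; 4, 7 and 11 are purchased and enter without prior steps.

Step 4 (key step). The most likely failure is slow or reversible addition of the ester-stabilised trimethylenemethane anion to the electron-rich aldehyde, so that the zwitterion is lost to protodesilylation or oligomerisation. Base-mediated migration of the exocyclic double bond into conjugation with the ester and insufficient facial discrimination by the ligand come next. The fallback sets out from 7 and comes back at 8; it forms the same two bonds one after the other under auxiliary control.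
- Purchased (S)-4-benzyl-3-(chloroacetyl)oxazolidin-2-one is heated with triethyl phosphite (Arbuzov reaction) to give (S)-4-benzyl-3-[(diethoxyphosphoryl)acetyl]oxazolidin-2-one F1.
- Horner–Wadsworth–Emmons reaction of F1 with acetoxyacetone (LiCl, i-Pr2NEt, MeCN) gives (S)-3-[(E)-4-acetoxy-3-methylbut-2-enoyl]-4-benzyloxazolidin-2-one F2.
- Bu2BOTf and Et3N deprotonate the methyl group cis to the carbonyl; the boron dienolate adds to 7 at its α-carbon through a Zimmerman–Traxler chair (Evans syn aldol, C2–C3) to give the (2S,3S) aldol adduct F3.
- Pd(PPh3)4 with Et3N in THF ionises the allylic acetate of F3, and the secondary hydroxyl closes the ring (O1–C5) to the tetrahydrofuran imide F4.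
- MeOMgBr in MeOH–CH2Cl2 at 0 °C exchanges the auxiliary for the methyl ester and gives 8.

Step 6. The tertiary cation at C4 is flanked by the acidic C3–H, so loss of that proton to a conjugated allylic alcohol may compete with the hydride shift, and the Lewis acid may ionise the benzylic C2–O1 bond. The fallback sets out from 8 and comes back at 10 without an epoxide or a Lewis acid.
- Hydroboration of 8 with 9-BBN, then oxidation with NaBO3·4H2O, gives methyl (2S,3S,4S)-2-[4-(benzyloxy)-3-methoxyphenyl]-4-(hydroxymethyl)tetrahydrofuran-3-carboxylate F5, expected mainly as the 3,4-cis isomer because the borane approaches anti to the ester.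
- Dess–Martin oxidation gives the 3,4-cis aldehyde methyl (2S,3S,4R)-2-[4-(benzyloxy)-3-methoxyphenyl]-4-formyltetrahydrofuran-3-carboxylate F6.
- Catalytic DBU in CH2Cl2 epimerises C4 of F6 to the all-trans aldehyde 10.

Step 9. Facial selectivity may be poor if chelation of zinc to the ester carbonyl or non-chelated attack competes with the O1 chelate, since the carbinol centre rests on substrate control alone. The fallback sets out from 14 and comes back at 15 and replaces substrate control by reagent control: Corey–Bakshi–Shibata reduction with BH3·SMe2 and the (S)-2-methyl-oxazaborolidine, the antipode that the standard model (aryl as the large group) assigns to the (R)-carbinol. It makes no compound beyond those of the route (F0).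

Step 11. Once the para-phenols are unmasked, hydrogenolysis may go on to cleave the benzylic carbinol C–OH bond or the benzylic C2–O1 ring bond. The fallback sets out from 14 and comes back at 17; it removes the benzyl groups while the carbinol carbon is still a ketone.
- Hydrogenolysis of 14 (H2, Pd on carbon, EtOAc) gives methyl (2S,3S,4S)-4-(3,4-dihydroxybenzoyl)-2-(4-hydroxy-3-methoxyphenyl)tetrahydrofuran-3-carboxylate F7.
- Ac2O and pyridine give the triacetate methyl (2S,3S,4S)-2-(4-acetoxy-3-methoxyphenyl)-4-(3,4-diacetoxybenzoyl)tetrahydrofuran-3-carboxylate F8.
- Zn(BH4)2, as in step 9, gives methyl (2S,3S,4S)-2-(4-acetoxy-3-methoxyphenyl)-4-[(R)-(3,4-diacetoxyphenyl)(hydroxy)methyl]tetrahydrofuran-3-carboxylate F9.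
- Excess LiAlH4 reduces the methyl ester and cleaves the three aryl acetates in one operation and gives 17.

Step 3. The Lewis acid may cause loss of the allylic trimethylsilyl group or closure to the butenolide during the silyl-to-acetyl exchange. The fallback sets out from 4 and comes back at 6; it builds the alkene with the acetate already in place.
- 4 is added to acetoxyacetyl chloride (CuI catalysis, THF, −78 °C) to give 1-acetoxy-3-(trimethylsilyl)propan-2-one F10.
- Wittig olefination of F10 with methyl (triphenylphosphoranylidene)acetate in toluene at 80 °C gives 6. The geometric isomer formed alongside need not be removed, because both isomers ionise to the same palladium complex in step 4.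

## Further compounds

F1 | step 4 | (S)-4-benzyl-3-[(diethoxyphosphoryl)acetyl]oxazolidin-2-one | CCOP(=O)(OCC)CC(=O)N1[C@@H](Cc2ccccc2)COC1=O
F2 | step 4 | (S)-3-[(E)-4-acetoxy-3-methylbut-2-enoyl]-4-benzyloxazolidin-2-one | CC(=O)OC/C(C)=C/C(=O)N1[C@@H](Cc2ccccc2)COC1=O
F3 | step 4 | (S)-3-{(2S,3S)-2-[3-acetoxyprop-1-en-2-yl]-3-[4-(benzyloxy)-3-methoxyphenyl]-3-hydroxypropanoyl}-4-benzyloxazolidin-2-one | COc1cc([C@@H](O)[C@H](C(=C)COC(C)=O)C(=O)N2[C@@H](Cc3ccccc3)COC2=O)ccc1OCc1ccccc1
F4 | step 4 | (S)-4-benzyl-3-{[(2S,3S)-2-[4-(benzyloxy)-3-methoxyphenyl]-4-methylidenetetrahydrofuran-3-yl]carbonyl}oxazolidin-2-one | COc1cc([C@H]2OCC(=C)[C@@H]2C(=O)N2[C@@H](Cc3ccccc3)COC2=O)ccc1OCc1ccccc1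
F5 | step 6 | methyl (2S,3S,4S)-2-[4-(benzyloxy)-3-methoxyphenyl]-4-(hydroxymethyl)tetrahydrofuran-3-carboxylate (3,4-cis) | COc1cc([C@H]2OC[C@H](CO)[C@@H]2C(=O)OC)ccc1OCc1ccccc1
F6 | step 6 | methyl (2S,3S,4R)-2-[4-(benzyloxy)-3-methoxyphenyl]-4-formyltetrahydrofuran-3-carboxylate (C4 epimer of 10) | COc1cc([C@H]2OC[C@H](C=O)[C@@H]2C(=O)OC)ccc1OCc1ccccc1
F0 | step 9 | none | none
F7 | step 11 | methyl (2S,3S,4S)-4-(3,4-dihydroxybenzoyl)-2-(4-hydroxy-3-methoxyphenyl)tetrahydrofuran-3-carboxylate | COc1cc([C@H]2OC[C@@H](C(=O)c3ccc(O)c(O)c3)[C@@H]2C(=O)OC)ccc1O
F8 | step 11 | methyl (2S,3S,4S)-2-(4-acetoxy-3-methoxyphenyl)-4-(3,4-diacetoxybenzoyl)tetrahydrofuran-3-carboxylate | COc1cc([C@H]2OC[C@@H](C(=O)c3ccc(OC(C)=O)c(OC(C)=O)c3)[C@@H]2C(=O)OC)ccc1OC(C)=O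
F9 | step 11 | methyl (2S,3S,4S)-2-(4-acetoxy-3-methoxyphenyl)-4-[(R)-(3,4-diacetoxyphenyl)(hydroxy)methyl]tetrahydrofuran-3-carboxylate | COc1cc([C@H]2OC[C@@H]([C@@H](O)c3ccc(OC(C)=O)c(OC(C)=O)c3)[C@@H]2C(=O)OC)ccc1OC(C)=O
F10 | step 3 | 1-acetoxy-3-(trimethylsilyl)propan-2-one | CC(=O)OCC(=O)C[Si](C)(C)C
A1 | alternative 1 | [3,4-bis(benzyloxy)phenyl][(3S,4R,5S)-5-[4-(benzyloxy)-3-methoxyphenyl]-4-{[(tert-butyldimethylsilyl)oxy]methyl}tetrahydrofuran-3-yl]methanone | COc1cc([C@H]2OC[C@@H](C(=O)c3ccc(OCc4ccccc4)c(OCc5ccccc5)c3)[C@@H]2CO[Si](C)(C)C(C)(C)C)ccc1OCc1ccccc1
A2 | alternative 1 | (4R)-2-[4-(benzyloxy)-3-methoxyphenyl]-4-[3,4-bis(benzyloxy)phenyl]-4-[(E)-3-[(tert-butyldimethylsilyl)oxy]prop-1-en-1-yl]-1,3-dioxolane, either configuration at the acetal carbon; 4R follows from the chair model with both aryl groups equatorial | COc1cc(C2OC[C@@](O2)(/C=C/CO[Si](C)(C)C(C)(C)C)c2ccc(OCc3ccccc3)c(OCc3ccccc3)c2)ccc1OCc1ccccc1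
A3 | alternative 2 | tert-butyl (2S,3S,4S)-2-[4-(benzyloxy)-3-methoxyphenyl]-4-{(R)-[3,4-bis(benzyloxy)phenyl][(tert-butyldimethylsilyl)oxy]methyl}tetrahydrofuran-3-carboxylate | COc1cc([C@H]2OC[C@@H]([C@@H](O[Si](C)(C)C(C)(C)C)c3ccc(OCc4ccccc4)c(OCc5ccccc5)c3)[C@@H]2C(=O)OC(C)(C)C)ccc1OCc1ccccc1
A4 | alternative 2 | tert-butyl (3S,4R)-3-({[4-(benzyloxy)-3-methoxybenzyl]oxy}methyl)-4-[3,4-bis(benzyloxy)phenyl]-4-[(tert-butyldimethylsilyl)oxy]-2-diazobutanoate | COc1cc(COC[C@@H]([C@@H](O[Si](C)(C)C(C)(C)C)c2ccc(OCc3ccccc3)c(OCc4ccccc4)c2)C(=[N+]=[N-])C(=O)OC(C)(C)C)ccc1OCc1ccccc1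
A5 | alternative 3 | {(2S,3R,4S)-4-{(R)-[3,4-bis(benzyloxy)phenyl](hydroxy)methyl}-2-(4-hydroxy-3-methoxyphenyl)tetrahydrofuran-3-yl}methyl acetate | COc1cc([C@H]2OC[C@@H]([C@@H](O)c3ccc(OCc4ccccc4)c(OCc5ccccc5)c3)[C@@H]2COC(C)=O)ccc1O
A6 | alternative 3 | [3-[3,4-bis(benzyloxy)phenyl]-2-(4-hydroxy-3-methoxyphenyl)-4-(hydroxymethyl)cyclobutyl]methyl acetate, aryl groups cis to each other and trans to the two cis CH2 groups, single enantiomer as in the SMILES | COc1cc([C@H]2[C@@H](c3ccc(OCc4ccccc4)c(OCc5ccccc5)c3)[C@H](CO)[C@@H]2COC(C)=O)ccc1O
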